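**Time out.** Divide the rate of target by the rate of other capture product: the pace of a shared earlier step cancels, but [second nucleophile] stays in the ratio, and that concentration moves with the clock.

all flasks: starting material 0.043 M; first nucleophile 0.0473 M
- ochre: second nucleophile 0.11 M; run made earlier
- grey: second nucleophile 0.17 M; run made earlier
- flask: second nucleophile 0.0774 M; time 4.0 min

- ochre (time / min: other capture product / %, target / %): 0.200: 3.0, 0.6; 0.667: 9.5, 0; 1.00: 15.1, 0; 1.50: 22.9, 1.3; 2.50: 34.2, 1.8; 3.00: 37.7, 2.5; 4.00: 44.7, 3.5
- grey (time / min: other capture product / %, target / %): 0.200: 3.3, 1.4; 0.667: 9.8, 0.8; 1.00: 14.4, 0.9; 1.50: 20.4, 0.5; 2.50: 33.4, 0.7; 3.00: 38.0, 0; 4.00: 47.1, 2.1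

(readings scatter by 1 percentage point)

1. share of other capture product in other capture product plus target at 4.0 s
2. share of other capture product in other capture product plus target at 30 s
3. share of other capture product in other capture product plus target at 4.0 min
4. which of other capture product and target there is more of at 4.0 min

- a reading or a percentage of target counts all its forms, free or not

**Main step.** At 4.0 min, other capture product reads 44.7 % in ochre and 47.1 % in grey, though grey was charged with more second nucleophile. So I place its pace in a step before capture, a rate-limiting step. With second nucleophile as the sole taker, the share would be 100 %.

**Second taker.** Now let first nucleophile compete. At 4.0 min, target reads 2.1 % in grey, less than the 3.5 % in ochre. I suppose that both captures draw on one precursor, so that the pace cancels in their ratio. I take [second nucleophile] midway through each run, its charge less half of what other capture product used. Multiplying this by the target/other ratio gives 0.00786 M in ochre and 0.00713 M in grey. Their mean, 0.00749 M, is the split constant: [second nucleophile] times target formed per other capture product formed, at [first nucleophile] of 0.0473 M. It is a rough reading, since each target reading scatters by 1 percentage point. At the flask's charged 0.0774 M, it gives me a share of 91.2 % for 4.0 s and 30 s.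

**The drawdown.** Capture consumes second nucleophile. If the flask reaches the ochre and grey mean of 45.9 % other capture product at 4.0 min, its midway [second nucleophile] is 0.0675 M, and my share falls to 90.0 %. Any further loss of second nucleophile lowers this, but I have no reading of second nucleophile to size it.

**The forecast.** The forecast gives 93.5 %, 93 % and 91 %, with other capture product ahead: “That fits competitive capture, with ratio ≈ 0.0063/[second nucleophile].” Its shares stand above mine.

**The result.** The flask gives 96.6 %, 96.2 % and 92.0 %, with other capture product ahead at 43.8 % against 3.83 % of target; 14 % of its second nucleophile remains at 4.00 min.

    starting material → intermediate (k = 0.00280 s⁻¹)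
    first nucleophile + intermediate → target (k = 9.20 M⁻¹ s⁻¹)
    second nucleophile + intermediate → other capture product (k = 160 M⁻¹ s⁻¹)
    intermediate → solvolysis product (k = 0.130 s⁻¹)
    crystals ⇌ target, rate k5*(cs5 - [target]) while solid is left; crystals form when [target] > cs5 (solubility = 34.0 mM, k = 1.10 s⁻¹)
    second nucleophile → decomposed reagent (k = 0.00550 s⁻¹)
    intermediate → side product (k = 0.00280 s⁻¹)

Charging 0.11 M of starting material instead is a change that pulls the share away from the forecast's number. With that neighbour's 38.7 % of other capture product, midway [second nucleophile] is 0.0561 M, and the split constant gives 88.2 %. The neighbour stands at 83.8 % at 4.0 min, 7.2 points below the forecast's figure, with 0.958 % of its second nucleophile left.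

The numbers in the tables were computed on assumed constants; scatter was added.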